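**Retrosynthetic overview**

1. Bromophycolide H ⇐ macrolide 15 by removal of the phenol acetate and the C11 trifluoroacetate.
2. 15 ⇐ acyclic tris(β‑bromo tertiary trifluoroacetate) 13 in one operation: the cyclohexane closes first (C2–C7, allylsilane terminator), then the 16‑membered lactone (C15–O, tert‑butyl ester carbonyl). The arene ring is bought.
3. 13 ⇐ tris‑epoxide 11 by SN2 bromide opening (every C–Br centre by inversion) and O‑trifluoroacetylation.
4. 11 ⇐ Suzuki union (C1–C2) of benzylic bromide 10 with alkenylboronate 6; 6 ⇐ silylmethylboration of alkyne 5 ⇐ propargylation of tris‑epoxy alcohol 3.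
5. 3 ⇐ farnesol by Sharpless epoxidation (C6, C7) then Shi epoxidation (C10, C11, C14); these two steps carry all absolute stereochemistry.

Assumption: C‑locants in the text (C1 to C15) are those of the diterpene chain in the target (C1 benzylic, C3 the methylidene‑bearing carbon, C15 the lactone O‑bearing carbon); D‑(−)‑diethyl tartrate and the L‑fructose‑derived Shi ketone are bought as chiral reagents.

**Route**

Step 1
Reactants: 1 (2E,6E)-farnesol
Product: 2 (2R,3R)-2,3-epoxyfarnesol
Conditions: Ti(OiPr)4 (10 mol %), D‑(−)‑diethyl tartrate (12 mol %), t‑BuOOH, 4 Å MS, CH2Cl2, −20 °C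
Reagents that add atoms: tert‑butyl hydroperoxide, CC(C)(C)OO
Why: Sharpless asymmetric epoxidation reaches only the allylic‑alcohol alkene, and the D‑tartrate delivers oxygen to the face that gives the (2R,3R) epoxide, which fixes the future C6 and C7.

Step 2
Reactants: 2 (2R,3R)-2,3-epoxyfarnesol
Product: 3 (2R,3R,6S,7S,10S)-2,3:6,7:10,11-triepoxy-3,7,11-trimethyldodecan-1-ol
Conditions: L‑fructose‑derived Shi ketone (0.6 equiv), KHSO5 (as 2KHSO5·KHSO4·K2SO4), K2CO3, Bu4NHSO4, Na2B4O7 buffer, MeCN/CH2(OMe)2/H2O, 0 °C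
Reagents that add atoms: potassium peroxymonosulfate, [K+].[O-]S(=O)(=O)OO
Why: Shi epoxidation through the chiral dioxirane (spiro transition state) converts both remaining trisubstituted alkenes under reagent control into the (6S,7S) and (10S) epoxides, the future C10, C11 and C14.

Step 3
Reactants: 3 (2R,3R,6S,7S,10S)-2,3:6,7:10,11-triepoxy-3,7,11-trimethyldodecan-1-ol
Product: 5 (5R,6R,9S,10S,13S)-5,6:9,10:13,14-triepoxy-6,10,14-trimethylpentadec-1-yne, via triflate 4 (not isolated)
Conditions: Tf2O, 2,6‑lutidine, CH2Cl2, −78 °C; then LiCH2C≡CLi (propyne, 2 n‑BuLi, TMEDA), THF, −78 to −30 °C; H2O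
Reagents that add atoms: 1,3‑dilithiopropyne (from propyne and n‑BuLi), [Li]CC#C[Li]
Why: The primary triflate is displaced in an SN2 reaction by the sp3 carbon of the propargylic dianion much faster than any epoxide opens at low temperature, so C4 to C2 are added with all five stereocentres untouched (propargyl dianion alkylation).

Step 4
Reactants: 5 (5R,6R,9S,10S,13S)-5,6:9,10:13,14-triepoxy-6,10,14-trimethylpentadec-1-yne
Product: 6 2-[(1Z,5R,6R,9S,10S,13S)-5,6:9,10:13,14-triepoxy-6,10,14-trimethyl-2-(trimethylsilylmethyl)pentadec-1-en-1-yl]-4,4,5,5-tetramethyl-1,3,2-dioxaborolane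
Conditions: CuCl (10 mol %), Xantphos (10 mol %), NaOtBu, B2pin2, Me3SiCH2I, THF, 23 °C
Reagents that add atoms: bis(pinacolato)diboron, CC1(C)OB(OC1(C)C)B1OC(C)(C)C(C)(C)O1; (iodomethyl)trimethylsilane, C[Si](C)(C)CI
Why: Copper‑catalysed carboboration adds boron to the terminal carbon and copper to the internal carbon in a syn fashion, and the alkenylcopper is alkylated with retention, so boron ends cis to CH2SiMe3 (Z alkene) and no stereocentre is touched.

Step 5
Reactants: 7 4-hydroxy-3-methylbenzoic acid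
Product: 8 4-acetoxy-3-methylbenzoic acid
Conditions: Ac2O, pyridine, 23 °C; H2O
Reagents that add atoms: acetic anhydride, CC(=O)OC(C)=O
Why: Pyridine‑promoted O‑acylation of the phenol (the mixed anhydride at the acid is hydrolysed on work‑up) makes the phenol oxygen non‑nucleophilic for the later cation chemistry.

Step 6
Reactants: 8 4-acetoxy-3-methylbenzoic acid
Product: 9 tert-butyl 4-acetoxy-3-methylbenzoate
Conditions: tert‑butyl 2,2,2‑trichloroacetimidate, BF3·OEt2 (5 mol %), CH2Cl2/cyclohexane, 23 °C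
Reagents that add atoms: tert‑butyl 2,2,2‑trichloroacetimidate, CC(C)(C)OC(=N)C(Cl)(Cl)Cl
Why: Acid‑catalysed tert‑butyl transfer from the imidate esterifies the acid without touching the aryl acetate and installs an ester that can later leave as isobutene.

Step 7
Reactants: 9 tert-butyl 4-acetoxy-3-methylbenzoate
Product: 10 tert-butyl 4-acetoxy-3-(bromomethyl)benzoate
Conditions: NBS, AIBN (5 mol %), PhCF3, 85 °C
Reagents that add atoms: N‑bromosuccinimide, O=C1CCC(=O)N1Br
Why: Wohl–Ziegler radical bromination takes the only benzylic C–H position, the ring being deactivated towards electrophilic bromination by the acetate and the ester.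

Step 8
Reactants: 6 2-[(1Z,5R,6R,9S,10S,13S)-5,6:9,10:13,14-triepoxy-6,10,14-trimethyl-2-(trimethylsilylmethyl)pentadec-1-en-1-yl]-4,4,5,5-tetramethyl-1,3,2-dioxaborolane; 10 tert-butyl 4-acetoxy-3-(bromomethyl)benzoate
Product: 11 tert-butyl 4-acetoxy-3-[(2Z,6R,7R,10S,11S,14S)-6,7:10,11:14,15-triepoxy-7,11,15-trimethyl-3-(trimethylsilylmethyl)hexadec-2-en-1-yl]benzoate
Conditions: Pd(dppf)Cl2 (5 mol %), K3PO4·H2O, toluene/THF, 45 °C
Reagents that add atoms: none
Why: Suzuki–Miyaura sp2–sp3 coupling forms C1–C2 with retention of alkene geometry, so C1 sits cis to CH2SiMe3 and trans to C4, and the mild heterogeneous base spares epoxides, allylsilane and aryl acetate.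

Step 9
Reactants: 11 tert-butyl 4-acetoxy-3-[(2Z,6R,7R,10S,11S,14S)-6,7:10,11:14,15-triepoxy-7,11,15-trimethyl-3-(trimethylsilylmethyl)hexadec-2-en-1-yl]benzoate
Product: 13 tert-butyl 4-acetoxy-3-[(2Z,6S,7R,10R,11S,14R)-6,10,14-tribromo-7,11,15-trimethyl-7,11,15-tris(trifluoroacetoxy)-3-(trimethylsilylmethyl)hexadec-2-en-1-yl]benzoate, via tris-bromohydrin 12 (not isolated)
Conditions: Li2NiBr4 (0.4 M in THF), 0 to 23 °C; then pyridine, (CF3CO)2O, −20 to 0 °C
Reagents that add atoms: dilithium tetrabromonickelate, [Li+].[Li+].Br[Ni-2](Br)(Br)Br; trifluoroacetic anhydride, O=C(OC(=O)C(F)(F)F)C(F)(F)F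
Why: The soft bromide of Li2NiBr4 opens each epoxide by SN2 at the less substituted carbon, so C6, C10 and C14 become C–Br centres by inversion while the tertiary C–O bonds keep their configuration, and the tertiary alkoxides are then acylated in the same flask (halohydrin formation, O‑acylation).

Step 10
Reactants: 13 tert-butyl 4-acetoxy-3-[(2Z,6S,7R,10R,11S,14R)-6,10,14-tribromo-7,11,15-trimethyl-7,11,15-tris(trifluoroacetoxy)-3-(trimethylsilylmethyl)hexadec-2-en-1-yl]benzoate
Product: 15 bromophycolide H phenol O-acetate C11 O-trifluoroacetate, via monocyclic ester 14 (not isolated)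
Conditions: (CF3)2CHOH/CH2Cl2 4:1, 2 mM (13 added over 8 h), 2,6‑di‑tert‑butyl‑4‑methylpyridine, 45 °C
Reagents that add atoms: none
Why: Proposed new method: in the ionising, non‑nucleophilic solvent each tertiary β‑bromo trifluoroacetate ionises with neighbouring‑bromine participation to a configurationally defined bromonium ion pair (the secondary C–Br centres never open); at C6–C7 the allylsilane attacks C7 through C2 anti to bromine in a chair transition state with the benzyl group and the C8 chain equatorial and loses Me3Si+, which gives only the exocyclic methylidene and sets C7 (net retention by double inversion) and C2 as (2R,6S,7S); at C14–C15 the carbonyl oxygen of the tert‑butyl ester opens the bromonium ion at C15 and loses isobutene to close the 16‑membered lactone; the C10–C11 ion pair can only return to its trifluoroacetate with retention; the closest known reactions are the enantiospecific polyene cyclisation of enantiopure bromohydrin derivatives, allylsilane‑terminated cation–olefin cyclisation and halolactonisation of tert‑butyl esters.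

Step 11
Reactants: 15 bromophycolide H phenol O-acetate C11 O-trifluoroacetate
Product: 16 bromophycolide H
Conditions: NaHCO3, MeOH, 23 °C
Reagents that add atoms: none
Why: Bicarbonate‑buffered methanolysis cleaves the activated aryl acetate and the tertiary trifluoroacetate, but is too weakly basic to close the bromohydrin to an epoxide or to open the hindered tertiary benzoate lactone (transesterification).

**Compound list**

1 | (2E,6E)-farnesol | OC/C=C(\C)CC/C=C(\C)CCC=C(C)C | starting material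
2 | (2R,3R)-2,3-epoxyfarnesol | OC[C@H]1O[C@]1(C)CC/C=C(\C)CCC=C(C)C | intermediate
3 | (2R,3R,6S,7S,10S)-2,3:6,7:10,11-triepoxy-3,7,11-trimethyldodecan-1-ol | OC[C@H]1O[C@]1(C)CC[C@@H]1O[C@@]1(C)CC[C@@H]1OC1(C)C | intermediate
4 | (2R,3R,6S,7S,10S)-2,3:6,7:10,11-triepoxy-3,7,11-trimethyldodecyl trifluoromethanesulfonate | O=S(=O)(OC[C@H]1O[C@]1(C)CC[C@@H]1O[C@@]1(C)CC[C@@H]1OC1(C)C)C(F)(F)F | intermediate
5 | (5R,6R,9S,10S,13S)-5,6:9,10:13,14-triepoxy-6,10,14-trimethylpentadec-1-yne | C#CCC[C@H]1O[C@]1(C)CC[C@@H]1O[C@@]1(C)CC[C@@H]1OC1(C)C | intermediate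
6 | 2-[(1Z,5R,6R,9S,10S,13S)-5,6:9,10:13,14-triepoxy-6,10,14-trimethyl-2-(trimethylsilylmethyl)pentadec-1-en-1-yl]-4,4,5,5-tetramethyl-1,3,2-dioxaborolane | CC1(C)OB(OC1(C)C)/C=C(\C[Si](C)(C)C)CC[C@H]1O[C@]1(C)CC[C@@H]1O[C@@]1(C)CC[C@@H]1OC1(C)C | intermediate
7 | 4-hydroxy-3-methylbenzoic acid | Cc1cc(ccc1O)C(=O)O | starting material
8 | 4-acetoxy-3-methylbenzoic acid | CC(=O)Oc1ccc(cc1C)C(=O)O | intermediate
9 | tert-butyl 4-acetoxy-3-methylbenzoate | CC(=O)Oc1ccc(cc1C)C(=O)OC(C)(C)C | intermediate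
10 | tert-butyl 4-acetoxy-3-(bromomethyl)benzoate | CC(=O)Oc1ccc(cc1CBr)C(=O)OC(C)(C)C | intermediate
11 | tert-butyl 4-acetoxy-3-[(2Z,6R,7R,10S,11S,14S)-6,7:10,11:14,15-triepoxy-7,11,15-trimethyl-3-(trimethylsilylmethyl)hexadec-2-en-1-yl]benzoate | CC(=O)Oc1ccc(cc1C/C=C(\C[Si](C)(C)C)CC[C@H]2O[C@]2(C)CC[C@@H]2O[C@@]2(C)CC[C@@H]2OC2(C)C)C(=O)OC(C)(C)C | intermediate
12 | tert-butyl 4-acetoxy-3-[(2Z,6S,7R,10R,11S,14R)-6,10,14-tribromo-7,11,15-trihydroxy-7,11,15-trimethyl-3-(trimethylsilylmethyl)hexadec-2-en-1-yl]benzoate (present as its alkoxide) | CC(=O)Oc1ccc(cc1C/C=C(\C[Si](C)(C)C)CC[C@H](Br)[C@](C)(O)CC[C@@H](Br)[C@@](C)(O)CC[C@@H](Br)C(C)(C)O)C(=O)OC(C)(C)C | intermediate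
13 | tert-butyl 4-acetoxy-3-[(2Z,6S,7R,10R,11S,14R)-6,10,14-tribromo-7,11,15-trimethyl-7,11,15-tris(trifluoroacetoxy)-3-(trimethylsilylmethyl)hexadec-2-en-1-yl]benzoate | CC(=O)Oc1ccc(cc1C/C=C(\C[Si](C)(C)C)CC[C@H](Br)[C@](C)(OC(=O)C(F)(F)F)CC[C@@H](Br)[C@@](C)(OC(=O)C(F)(F)F)CC[C@@H](Br)C(C)(C)OC(=O)C(F)(F)F)C(=O)OC(C)(C)C | intermediate
14 | tert-butyl 4-acetoxy-3-{[(1R,2S,3S)-3-bromo-2-[(3R,4S,7R)-3,7-dibromo-4,8-dimethyl-4,8-bis(trifluoroacetoxy)nonyl]-2-methyl-6-methylidenecyclohexyl]methyl}benzoate | C=C1CC[C@H](Br)[C@@](C)(CC[C@@H](Br)[C@@](C)(OC(=O)C(F)(F)F)CC[C@@H](Br)C(C)(C)OC(=O)C(F)(F)F)[C@@H]1Cc2cc(ccc2OC(C)=O)C(=O)OC(C)(C)C | intermediate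
15 | bromophycolide H phenol O-acetate C11 O-trifluoroacetate | C=C1CC[C@H](Br)[C@@]2(C)CC[C@@H](Br)[C@@](C)(OC(=O)C(F)(F)F)CC[C@@H](Br)C(C)(C)OC(=O)c3ccc(OC(C)=O)c(c3)C[C@H]12 | intermediate
16 | bromophycolide H, (2R,6S,7S,10R,11S,14R) in chain numbering | C=C1CC[C@H](Br)[C@@]2(C)CC[C@@H](Br)[C@@](C)(O)CC[C@@H](Br)C(C)(C)OC(=O)c3ccc(O)c(c3)C[C@H]12 | target

**Step count and risks**

Total steps: 11. Longest linear sequence: 8 (steps 1, 2, 3, 4, 8, 9, 10, 11 from farnesol); steps 5 to 7 make the arene partner, which joins at step 8.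

The three steps most likely to fail:

- **Step 10 (double ring closure).** Ionisation of the tertiary trifluoroacetates may be slow. The lactone closure competes with elimination at C15, with capture at C11 (12‑membered lactone) and with oligomers. The fallback sets out from 13 and comes back at 15, and it separates the two closures and changes the lactonising nucleophile. 13 is treated with Me3SiOTf (5 mol %) and 2,6‑di‑tert‑butyl‑4‑methylpyridine in CH2Cl2 at −78 °C, where only the allylsilane‑terminated closure runs, and 14 is isolated. Me3SiOTf/2,6‑lutidine at 0 °C then exchanges the tert‑butyl ester for a silyl ester, the monocyclic trimethylsilyl ester F1. F1 is lactonised on its own by slow addition to (CF3)2CHOH at 45 °C, the silyl ester carbonyl being the stronger internal nucleophile, to give 15.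

- **Step 9 (site of bromide attack).** Bromide may open the epoxides at the tertiary carbons instead. The fallback sets out from 11 and comes back at 15, and it reaches the same bromonium ions from the regioisomeric halohydrins. LiBr/AcOH in THF opens the three epoxides at the tertiary carbons with inversion to give the tris(tertiary bromide) triol F2. MsCl/Et3N then gives the tris‑mesylate F3. In buffered (CF3)2CHOH with Bu4NO2CCF3 each secondary mesylate ionises with participation of the neighbouring tertiary bromine (1,2‑bromine shift). This generates the bromonium ions of step 10, the rings close as there, C11 is captured by trifluoroacetate, and the product is 15.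

- **Step 4 (silylmethylboration).** Me3SiCH2I may be borylated directly or may alkylate the alkenylcopper too slowly. The fallback sets out from 5 and comes back at 11, and it replaces borylcupration/Suzuki by carbocupration/Negishi. Me3SiCH2MgCl/CuBr·SMe2 (Et2O/Me2S, −30 °C) adds syn across the alkyne with copper on the terminal carbon, and an iodine quench gives the alkenyl iodide F4. 10 with zinc dust/LiCl gives the benzylzinc bromide F5. Pd(PPh3)4‑catalysed coupling of F4 with F5 gives 11.

Further compounds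
F1 | step 10 | trimethylsilyl 4-acetoxy-3-{[(1R,2S,3S)-3-bromo-2-[(3R,4S,7R)-3,7-dibromo-4,8-dimethyl-4,8-bis(trifluoroacetoxy)nonyl]-2-methyl-6-methylidenecyclohexyl]methyl}benzoate | C=C1CC[C@H](Br)[C@@](C)(CC[C@@H](Br)[C@@](C)(OC(=O)C(F)(F)F)CC[C@@H](Br)C(C)(C)OC(=O)C(F)(F)F)[C@@H]1Cc2cc(ccc2OC(C)=O)C(=O)O[Si](C)(C)C
F2 | step 9 | tert-butyl 4-acetoxy-3-[(2Z,6R,7S,10S,11R,14S)-7,11,15-tribromo-6,10,14-trihydroxy-7,11,15-trimethyl-3-(trimethylsilylmethyl)hexadec-2-en-1-yl]benzoate | CC(=O)Oc1ccc(cc1C/C=C(\C[Si](C)(C)C)CC[C@@H](O)[C@@](C)(Br)CC[C@H](O)[C@](C)(Br)CC[C@H](O)C(C)(C)Br)C(=O)OC(C)(C)C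
F3 | step 9 | tert-butyl 4-acetoxy-3-[(2Z,6R,7S,10S,11R,14S)-7,11,15-tribromo-7,11,15-trimethyl-6,10,14-tris(methylsulfonyloxy)-3-(trimethylsilylmethyl)hexadec-2-en-1-yl]benzoate | CC(=O)Oc1ccc(cc1C/C=C(\C[Si](C)(C)C)CC[C@@H](OS(C)(=O)=O)[C@@](C)(Br)CC[C@H](OS(C)(=O)=O)[C@](C)(Br)CC[C@H](OS(C)(=O)=O)C(C)(C)Br)C(=O)OC(C)(C)C
F4 | step 4 | (1Z,5R,6R,9S,10S,13S)-5,6:9,10:13,14-triepoxy-1-iodo-6,10,14-trimethyl-2-(trimethylsilylmethyl)pentadec-1-ene | I/C=C(\C[Si](C)(C)C)CC[C@H]1O[C@]1(C)CC[C@@H]1O[C@@]1(C)CC[C@@H]1OC1(C)C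
F5 | step 4 | [2-acetoxy-5-(tert-butoxycarbonyl)benzyl]zinc bromide | Br[Zn]Cc1cc(ccc1OC(C)=O)C(=O)OC(C)(C)C
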